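**Retrosynthetic overview**

1. The target is traced back through hydrogenation to ring D, closed by an intramolecular carbonyl-ene reaction of a 1,2-diketone; ring C comes from a Diels–Alder reaction of buta-1,3-diene with a spiro 3-acyl-5,6-dihydropyran-2-one; the lactone ring comes from ester formation plus Knoevenagel condensation.
2. Ring A and the ether bridge are traced back (lactol reduction, oxidative excision of one carbon) to a bicyclo[3.2.1]oct-6-en-3-one made in one (4+3) cycloaddition of the 1,1-dimethyl-oxyallyl cation with a 5,5-disubstituted 1-acetoxycyclopentadiene; this forms the bond between the ring-A ketone carbon and its CH2 and the bond between the CMe2 carbon and the ring CH.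
3. Enabling feature: in ring A the ether-bearing CH lies between the CH2 and the CMe2 carbon (an oxyallyl unit), while the ketone carbon and the ring CH are both bonded to the spiro quaternary carbon (the two termini and the sp3 carbon of a cyclopentadiene). The OCH2 carbon of the tetrahydrofuran is one carbon of the diene's remaining double bond; the other is lost as formic acid when the ketone is unmasked.
4. Ring order: cyclopentane template (spiro carbon set by catalytic asymmetric hydroxymethylation), then ring A (key step), tetrahydrofuran, δ-lactone, ring C, ring D.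
5. All other stereocentres are relayed from the spiro carbon: face of the cycloaddition, exo hydride attack, Diels–Alder face, ene geometry.

Key step: step 5

Remark (locants): ent-kaurane numbering is used throughout. Ring A = C1 (ketone), C2 (CH2), C3 (CH–O), C4 (CMe2), C5 (CH), C10 (spiro carbon); C6 = OCH2 of the ether bridge; lactone = C7 (C=O), C8, C9, C10, C20 (OCH2); ring C = C8, C9, C11, C12, C13, C14; ring D = C8, C14, C13, C16 (C(OH)Me), C15 (ketone).

Remark (ligand): the BINAP antipode in step 1 is the one that gives the (S) keto ester.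

**Step 1**
Reactants: 1 methyl 2-oxocyclopentane-1-carboxylate; 2 formaldehyde (37% aqueous)
Product: 3 (S)-hydroxymethyl keto ester
Conditions: aq. HCHO, [Pd(BINAP)(OH2)2](OTf)2 (5 mol %, the antipode that gives (S)-3), THF, −20 °C
Reagents that add atoms: formaldehyde, C=O
Why: Catalytic enantioselective aldol reaction with formaldehyde (hydroxymethylation) through a chiral palladium enolate of the β-keto ester; the ligand shields one enolate face and sets the quaternary centre (future C10) as (S).

**Step 2**
Reactants: 3 (S)-hydroxymethyl keto ester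
Product: 4 (S)-silyl ether
Conditions: TBDPSCl, imidazole, DMF, rt
Reagents that add atoms: tert-butyl(chloro)diphenylsilane, CC(C)(C)[Si](Cl)(c1ccccc1)c1ccccc1
Why: Standard silylation of the primary alcohol; the bulky silyl ether later shields one face of the diene and should survive hydride, periodate and Lewis acid.

**Step 3**
Reactants: 4 (S)-silyl ether
Product: 5 (S)-cyclopentenone
Conditions: 2-iodoxybenzoic acid (IBX), DMSO/toluene, 70 °C
Reagents that add atoms: none
Why: IBX dehydrogenation of the ketone to the enone; only the CH2–CH2 side is enolizable because C10 is quaternary, so a single regioisomer is expected.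

**Step 4**
Reactants: 5 (S)-cyclopentenone
Product: 6 (S)-dienyl acetate
Conditions: isopropenyl acetate (solvent), TsOH·H2O (cat.), 95 °C, acetone distilled off
Reagents that add atoms: isopropenyl acetate, CC(=C)OC(C)=O
Why: Acid-catalysed enol acetylation; only the γ-hydrogens on C5 can be removed, so the homoannular dienyl acetate should form, and the quaternary C10 blocks 1,5-hydrogen shifts.

**Step 5**
Reactants: 6 (S)-dienyl acetate; 7 3-bromo-3-methylbutan-2-one
Product: 9 bicyclo[3.2.1]octenone cycloadduct, via oxyallyl cation 8 (not isolated)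
Conditions: Et3N, (CF3)2CHOH, 0 °C to rt, slow addition of 7 (excess)
Reagents that add atoms: 3-bromo-3-methylbutan-2-one, CC(C)(Br)C(C)=O
Why: Triethylamine enolizes 7 towards its methyl group and the tertiary bromide ionizes in the fluorinated alcohol to the 1,1-dimethyl-oxyallyl cation 8, which adds across the two termini of the cyclopentadiene unit of 6 in a (4+3) cycloaddition and so forms the C1–C2 and C4–C5 bonds in one operation (C1 is the acetoxy-bearing terminus, later the ketone; C5 is the unsubstituted terminus). The closest known reaction type is the (4+3) cycloaddition of oxyallyl cations from α-halo ketones with cyclopentadienes and furans, including gem-dimethyl oxyallyl cations and 5,5-disubstituted cyclopentadienes. It closes the cycloheptenone ring by addition of the three-carbon 2π cation onto the 4π diene (concerted but asynchronous, or cation capture followed by enolate closure), and because the diene is cyclic the same event defines six-membered ring A (C1–C2–C3–C4–C5–C10), bridged by a two-carbon etheno unit. The new stereocentres C1 and C5 are set together by the face of attack: the pre-set C10 should direct the cation to the face of the flat ester and away from the silyloxymethyl arm, which places the future C20 carbon axial on ring A as the target requires. The step needs the CMe2 terminus to bond to the unsubstituted diene terminus; that terminus is the most nucleophilic carbon of the vinylogous enol acetate, the cation carries most charge at its tertiary carbon, and the other orientation would create three contiguous fully substituted carbons. No endo/exo question arises because each oxyallyl terminus carries two identical substituents.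

**Step 6**
Reactants: 9 bicyclo[3.2.1]octenone cycloadduct
Product: 11 triol, via endo alcohol 10 (not isolated)
Conditions: Li[(s-Bu)3BH], THF, −78 °C; then LiAlH4, 0 °C
Reagents that add atoms: none
Why: Hydride reduction; the bulky borohydride should attack the C3 ketone from the exo face, away from the two-carbon bridge (as in tropinone-type bicyclo[3.2.1]octan-3-ones), giving the endo C3 hydroxyl, and LiAlH4 then reduces the ester to the C20 carbinol and cleaves the bridgehead acetate.

**Step 7**
Reactants: 11 triol
Product: 13 keto lactol, via hydroxy dialdehyde 12 (not isolated)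
Conditions: OsO4 (cat.), NaIO4 (excess), 2,6-lutidine, dioxane/H2O, rt
Reagents that add atoms: sodium periodate, [Na+].[O-]I(=O)(=O)=O; osmium tetroxide (oxygen carrier), O=[Os](=O)(=O)=O
Why: Lemieux–Johnson oxidation: syn dihydroxylation and periodate cleavage of the etheno bridge gives a 1,2,3-triol array that loses its central carbon as formic acid, which unmasks the C1 ketone, while the aldehyde on C5 (now C6) is trapped as the lactol by the cis C3 hydroxyl.

**Step 8**
Reactants: 13 keto lactol
Product: 14 ring A–tetrahydrofuran keto alcohol
Conditions: Et3SiH, BF3·OEt2, CH2Cl2, −78 to −20 °C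
Reagents that add atoms: none
Why: Ionic hydrogenation of the lactol through its non-bridgehead oxocarbenium ion gives the cyclic ether; C3 and C5 are untouched and the isolated ketone should not be reduced at low temperature.

**Step 9**
Reactants: 14 ring A–tetrahydrofuran keto alcohol; 15 methyl 4,4-dimethoxy-3-oxopentanoate
Product: 16 β-keto ester
Conditions: toluene, 110 °C, methanol distilled off
Reagents that add atoms: methyl 4,4-dimethoxy-3-oxopentanoate, COC(=O)CC(=O)C(C)(OC)OC
Why: Thermal transesterification of the β-keto ester through its acylketene acylates the only hydroxyl (C20); no stereocentre is formed.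

**Step 10**
Reactants: 16 β-keto ester
Product: 17 primary alcohol
Conditions: HF·pyridine, pyridine/THF, 0 °C to rt
Reagents that add atoms: none
Why: Fluoride cleavage of the silyl ether under non-basic conditions, chosen to avoid a 1,3-acyl shift between the two oxymethyl arms, which would epimerize C10.

**Step 11**
Reactants: 17 primary alcohol
Product: 18 aldehyde
Conditions: Dess–Martin periodinane, NaHCO3, CH2Cl2, rt
Reagents that add atoms: none
Why: Dess–Martin oxidation of the neopentyl primary alcohol to the C9 aldehyde, which cannot enolize or eliminate.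

**Step 12**
Reactants: 18 aldehyde
Product: 19 spiro unsaturated δ-lactone (dienophile)
Conditions: piperidine (cat.), AcOH (cat.), 4 Å molecular sieves, benzene, 60 °C
Reagents that add atoms: none
Why: Intramolecular Knoevenagel condensation of the active methylene (C8) with the aldehyde (C9) closes the six-membered lactone ring as the alkylidene β-keto lactone; no stereocentre is formed.

**Step 13**
Reactants: 19 spiro unsaturated δ-lactone (dienophile); 20 buta-1,3-diene
Product: 21 Diels–Alder adduct
Conditions: buta-1,3-diene (excess), BHT, toluene, 130 °C, sealed tube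
Reagents that add atoms: buta-1,3-diene, C=CC=C
Why: Diels–Alder reaction of the doubly activated dienophile; suprafacial addition makes the acyl group on C8 and the hydrogen on C9 cis, and the diene should approach the face flanked by the flat ring-A carbonyl, away from the C5 methine with its OCH2 and CMe2 neighbours, which sets C8 and C9 relative to C10.

**Step 14**
Reactants: 21 Diels–Alder adduct
Product: 22 α-diketone
Conditions: CF3CO2H/H2O, CHCl3, 0 °C to rt
Reagents that add atoms: water, O
Why: Acid hydrolysis of the dimethyl ketal liberates the 1,2-diketone; the lactone and the ether bridge should be stable to aqueous acid.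

**Step 15**
Reactants: 22 α-diketone
Product: 23 ene product (11,12-didehydro target)
Conditions: SnCl4, CH2Cl2, −78 to −20 °C
Reagents that add atoms: none
Why: Lewis acid-promoted intramolecular carbonyl-ene reaction of the activated 1,2-diketone: the axial acyl group can reach only C13 on its own face of ring C (five-membered closure, fixing C13), and the carbonyl oxygen must point towards the C11 hydrogen it abstracts, so the C16 hydroxyl ends up on the side of the C9–C11–C12 bridge and the methyl outside, as in the target.

**Step 16**
Reactants: 23 ene product (11,12-didehydro target)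
Product: 24 CNP0538153.1 (target)
Conditions: H2 (1 atm), 10% Pd/C, EtOAc, rt
Reagents that add atoms: none
Why: Heterogeneous hydrogenation of the only C=C bond; no stereocentre is affected.

**Compound list**

1 | methyl 2-oxocyclopentane-1-carboxylate | COC(=O)C1CCCC1=O | starting material
2 | formaldehyde | C=O | starting material
3 | methyl (S)-1-(hydroxymethyl)-2-oxocyclopentane-1-carboxylate | O=C1CCC[C@]1(C(=O)OC)CO | intermediate
4 | methyl (S)-1-{[(tert-butyldiphenylsilyl)oxy]methyl}-2-oxocyclopentane-1-carboxylate | O=C1CCC[C@]1(C(=O)OC)CO[Si](c1ccccc1)(c1ccccc1)C(C)(C)C | intermediate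
5 | methyl (S)-1-{[(tert-butyldiphenylsilyl)oxy]methyl}-2-oxocyclopent-3-ene-1-carboxylate | O=C1C=CC[C@]1(C(=O)OC)CO[Si](c1ccccc1)(c1ccccc1)C(C)(C)C | intermediate
6 | methyl (S)-2-acetoxy-1-{[(tert-butyldiphenylsilyl)oxy]methyl}cyclopenta-2,4-diene-1-carboxylate | CC(=O)OC1=CC=C[C@]1(C(=O)OC)CO[Si](c1ccccc1)(c1ccccc1)C(C)(C)C | intermediate
7 | 3-bromo-3-methylbutan-2-one | CC(C)(Br)C(C)=O | starting material
8 | 1,1-dimethyl-2-oxyallyl cation (zwitterion) | C=C([O-])[C+](C)C | intermediate
9 | methyl 1-acetoxy-8-{[(tert-butyldiphenylsilyl)oxy]methyl}-4,4-dimethyl-3-oxobicyclo[3.2.1]oct-6-ene-8-carboxylate, ester syn to the three-carbon ketone bridge, silyloxymethyl syn to the etheno bridge | CC1(C)C(=O)C[C@@]2(OC(C)=O)C=C[C@@H]1[C@]2(C(=O)OC)CO[Si](c1ccccc1)(c1ccccc1)C(C)(C)C | intermediate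
10 | 3-endo alcohol of 9 (hydroxyl syn to the etheno bridge) | CC1(C)[C@@H](O)C[C@@]2(OC(C)=O)C=C[C@@H]1[C@]2(C(=O)OC)CO[Si](c1ccccc1)(c1ccccc1)C(C)(C)C | intermediate
11 | 8-{[(tert-butyldiphenylsilyl)oxy]methyl}-8-(hydroxymethyl)-4,4-dimethylbicyclo[3.2.1]oct-6-ene-1,3-diol, 3-hydroxyl endo, hydroxymethyl syn to the three-carbon bridge | CC1(C)[C@@H](O)C[C@@]2(O)C=C[C@@H]1[C@]2(CO)CO[Si](c1ccccc1)(c1ccccc1)C(C)(C)C | intermediate
12 | 2-{[(tert-butyldiphenylsilyl)oxy]methyl}-1,5-dihydroxy-2-(hydroxymethyl)-4,4-dimethylcyclohexane-1,3-dicarbaldehyde | CC1(C)[C@@H](O)C[C@@](O)(C=O)[C@@](CO)(CO[Si](c2ccccc2)(c2ccccc2)C(C)(C)C)[C@H]1C=O | intermediate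
13 | 2-{[(tert-butyldiphenylsilyl)oxy]methyl}-7-hydroxy-2-(hydroxymethyl)-8,8-dimethyl-6-oxabicyclo[3.2.1]octan-3-one (lactol, both anomers) | CC1(C)[C@@H]2CC(=O)[C@](CO[Si](c3ccccc3)(c3ccccc3)C(C)(C)C)(CO)[C@H]1C(O)O2 | intermediate
14 | 2-{[(tert-butyldiphenylsilyl)oxy]methyl}-2-(hydroxymethyl)-8,8-dimethyl-6-oxabicyclo[3.2.1]octan-3-one, hydroxymethyl on the ring face opposite the oxygen bridge | CC1(C)[C@@H]2CC(=O)[C@](CO[Si](c3ccccc3)(c3ccccc3)C(C)(C)C)(CO)[C@H]1CO2 | intermediate
15 | methyl 4,4-dimethoxy-3-oxopentanoate | COC(=O)CC(=O)C(C)(OC)OC | starting material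
16 | 4,4-dimethoxy-3-oxopentanoate ester of the C20 hydroxyl of 14 | CC1(C)[C@@H]2CC(=O)[C@](CO[Si](c3ccccc3)(c3ccccc3)C(C)(C)C)(COC(=O)CC(=O)C(C)(OC)OC)[C@H]1CO2 | intermediate
17 | [2-(hydroxymethyl)-8,8-dimethyl-3-oxo-6-oxabicyclo[3.2.1]octan-2-yl]methyl 4,4-dimethoxy-3-oxopentanoate | CC1(C)[C@@H]2CC(=O)[C@](CO)(COC(=O)CC(=O)C(C)(OC)OC)[C@H]1CO2 | intermediate
18 | (2-formyl-8,8-dimethyl-3-oxo-6-oxabicyclo[3.2.1]octan-2-yl)methyl 4,4-dimethoxy-3-oxopentanoate | CC1(C)[C@@H]2CC(=O)[C@](C=O)(COC(=O)CC(=O)C(C)(OC)OC)[C@H]1CO2 | intermediate
19 | 3-(2,2-dimethoxypropanoyl)-5,6-dihydro-2H-pyran-2-one spiro-fused at its C5 to C2 of 8,8-dimethyl-6-oxabicyclo[3.2.1]octan-3-one | CC1(C)[C@@H]2CC(=O)[C@]3(COC(=O)C(C(=O)C(C)(OC)OC)=C3)[C@H]1CO2 | intermediate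
20 | buta-1,3-diene | C=CC=C | starting material
21 | Diels–Alder adduct: cyclohex-3-ene ring C cis-fused to the δ-lactone, C8 bearing the 2,2-dimethoxypropanoyl group cis to the hydrogen on C9 | CC1(C)[C@@H]2CC(=O)[C@]3(COC(=O)[C@@]4(C(=O)C(C)(OC)OC)CC=CC[C@H]43)[C@H]1CO2 | intermediate
22 | 1,2-diketone (2-oxopropanoyl on C8) corresponding to 21 | CC1(C)[C@@H]2CC(=O)[C@]3(COC(=O)[C@@]4(C(=O)C(C)=O)CC=CC[C@H]43)[C@H]1CO2 | intermediate
23 | 11,12-didehydro derivative of the target (bicyclo[3.2.1]oct-2-ene ring C/D unit, C16 hydroxyl towards the C11=C12 bridge) | CC1(C)[C@@H]2CC(=O)[C@]3(COC(=O)[C@@]45C[C@@H](C=C[C@H]43)[C@@](C)(O)C5=O)[C@H]1CO2 | intermediate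
24 | CNP0538153.1 | CC1(C)[C@@H]2CC(=O)[C@]3(COC(=O)[C@@]45C[C@@H](CC[C@H]43)[C@@](C)(O)C5=O)[C@H]1CO2 | target

**Totals**

Total step count: 16. Longest linear sequence: 16 steps (all building blocks are commercial).

**Steps most likely to fail**

Step 5. The oxyallyl cation may be captured by the fluorinated alcohol or rearrange by the Favorskii path faster than the hindered, only moderately electron-rich dienyl acetate traps it. The enol acetate may also be lost by acyl transfer, and face discrimination may erode in the strongly ionizing medium. The fallback sets out from enone 5 and bromoketone 7 and comes back at triol 11. Enone 5 would be converted with TESOTf and Et3N (CH2Cl2, −78 °C) into the more nucleophilic triethylsilyl dienol ether F1. Bromoketone 7 would be brominated (Br2, cat. HBr, AcOH) to 1,3-dibromo-3-methylbutan-2-one F2. Reductive (4+3) cycloaddition of F1 with the zinc-bound oxyallyl generated from F2 and zinc–copper couple (Zn–Cu) in 1,2-dimethoxyethane, an aprotic medium without base, should give the bridgehead triethylsilyl ether cycloadduct F3. The hydride sequence of step 6 would give the silyl ether diol F4, and aqueous AcOH/THF would remove the triethylsilyl group to give 11.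

Step 13. Cycloaddition at the neopentyl-type β-carbon of 19 may be slower than thermal decomposition of the dienophile or polymerization of the diene. The fallback sets out from 19 and comes back at 21. The more reactive 2-(trimethylsilyloxy)buta-1,3-diene should add at lower temperature (toluene, 60–80 °C) to give the silyl enol ether adduct F5, with the siloxy group on C12 because the nucleophilic diene terminus bonds to C9. CsF and PhNTf2 in 1,2-dimethoxyethane would convert it regiospecifically into the enol triflate F6. Reduction with Pd(OAc)2, PPh3, HCO2H and n-Bu3N in DMF at 60 °C would remove the oxygen and leave the C12=C13 alkene of 21.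

Step 15. After the C16–C13 bond has formed, the developing C12 cation may be captured by chloride instead of completing the hydrogen transfer. The fallback sets out from 22 and comes back at 24. Chloride capture would be made the intended path: TiCl4 in CH2Cl2 at −78 °C should give, by Prins cyclization with delivery of chloride from the metal alkoxide, the chlorohydrin F7 (chlorine on C12, cis to the C16 bridge; the hydroxyl is again held on the C12 side). Radical dechlorination with n-Bu3SnH and AIBN in benzene at 80 °C would then give the target 24 directly, without step 16.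

**Further compounds**

F1 | step 5 | methyl (S)-1-{[(tert-butyldiphenylsilyl)oxy]methyl}-2-(triethylsilyloxy)cyclopenta-2,4-diene-1-carboxylate | CC[Si](CC)(CC)OC1=CC=C[C@]1(C(=O)OC)CO[Si](c1ccccc1)(c1ccccc1)C(C)(C)C
F2 | step 5 | 1,3-dibromo-3-methylbutan-2-one | CC(C)(Br)C(=O)CBr
F3 | step 5 | methyl 8-{[(tert-butyldiphenylsilyl)oxy]methyl}-4,4-dimethyl-3-oxo-1-(triethylsilyloxy)bicyclo[3.2.1]oct-6-ene-8-carboxylate, ester syn to the three-carbon bridge | CC1(C)C(=O)C[C@@]2(O[Si](CC)(CC)CC)C=C[C@@H]1[C@]2(C(=O)OC)CO[Si](c1ccccc1)(c1ccccc1)C(C)(C)C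
F4 | step 5 | 1-O-triethylsilyl ether of triol 11 | CC1(C)[C@@H](O)C[C@@]2(O[Si](CC)(CC)CC)C=C[C@@H]1[C@]2(CO)CO[Si](c1ccccc1)(c1ccccc1)C(C)(C)C
F5 | step 13 | 12-(trimethylsilyloxy) analogue of 21 (silyl enol ether, C12=C13) | CC1(C)[C@@H]2CC(=O)[C@]3(COC(=O)[C@@]4(C(=O)C(C)(OC)OC)CC=C(O[Si](C)(C)C)C[C@H]43)[C@H]1CO2
F6 | step 13 | 12-(trifluoromethanesulfonyloxy) analogue of 21 (enol triflate, C12=C13) | CC1(C)[C@@H]2CC(=O)[C@]3(COC(=O)[C@@]4(C(=O)C(C)(OC)OC)CC=C(OS(=O)(=O)C(F)(F)F)C[C@H]43)[C@H]1CO2
F7 | step 15 | 12-chloro derivative of the target (chlorine cis to the C16 bridge) | CC1(C)[C@@H]2CC(=O)[C@]3(COC(=O)[C@@]45C[C@@H]([C@H](Cl)C[C@H]43)[C@@](C)(O)C5=O)[C@H]1CO2
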